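Take level capture, a ratio of target to other capture product of one, as the zero of the scale. Alpha is the flask asked about, followed so far, and eta differs from it in the charge of second nucleophile.

| setting | alpha | eta | flask |
|---|---|---|---|
| substrate | 0.50 M | 0.50 M | 0.50 M |
| first nucleophile | 0.50 M | 0.50 M | 0.500 M |
| second nucleophile | 0.55 M | 0.37 M | 0.550 M |
| protic impurity | 0.50 M | 0.50 M | 0.500 M |
| remark | the very flask that is asked about, followed so far | run made earlier |  |
| time |  |  | 15 d |

- alpha (time / d: target / %, other capture product / %): 1.25: 9.4, 28.5; 2.50: 12.5, 34.3; 4.00: 13.1, 36.2; 5.00: 12.9, 36.6; 6.00: 13.0, 37.0; 8.00: 14.5, 38.3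
- eta (time / d: target / %, other capture product / %): 1.04: 11.3, 18.4; 3.00: 16.6, 26.8; 5.00: 15.0, 27.8; 8.00: 16.5, 25.6; 12.0: 14.4, 27.3; 15.0: 15.8, 27.2

(standard deviation of a reading: 1 percentage point)



- ratio of target to other capture product at 2.0 h
- ratio of target to other capture product at 15 d
- which of target and other capture product there is more of at 15 d

I read the runs from the fastest rung down. The first rung is the split. The first readings give a ratio of 0.330 in alpha at 1.25 d and 0.614 in eta at 1.04 d, so the run charged with more second nucleophile has the lower ratio. I multiply each ratio by its charge of second nucleophile and average the two. This gives the even point, the [second nucleophile] at which both captures run level with first nucleophile held at its charge in these runs, a selectivity factor in concentration units. I read it as 0.204 M.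

The next rung is the stall. In eta the two products sum to 43.4% at 3.00 d. The last rung is the plateau, where the same sum in eta reads 43.0% at 15.0 d.

So I reckon two ratios for this flask. The time 2.0 h lies far earlier than the first reading, so I divide the even point by the charge and get 0.371. For 15 d I take the plateau, which reads 0.351 in alpha at 6.00 d.

The forecast says 0.3 at 2.0 h and 0.37 at 15 d, with other capture product ahead, and it pictures “an intermediate that either gives target unimolecularly”. My early ratio stands higher than its figure.

The flask gives 0.378 at 2.0 h and 0.358 at 15 d, with other capture product ahead, 37.2% against 13.3%.

    intermediate → solvolysis product (k = 0.0234 /min)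
    target ⇌ isomer of the product (K = 1.10, k = 5.09 × 10⁻⁴ /min)
    intermediate → side product (k = 0.00153 /min)
    substrate → intermediate (k = 5.02 × 10⁻⁴ /min)
    second nucleophile + protic impurity → quenched reagent (k = 8.46 × 10⁻⁴ /M/min)
    first nucleophile + intermediate → target (k = 0.0471 /M/min)
    second nucleophile + intermediate → other capture product (k = 0.114 /M/min)

The even point gave 0.371 for the early ratio of this flask. In this flask, target and isomer of the product relax by their step alone, both ways together, with a half-life of 0.495 d, far shorter than 15 d. At 15 d this flask holds 14.7% isomer of the product beside 13.3% target. For the neighbour charged with 0.94 M of second nucleophile, the even point gives 0.217, and that flask stands at 0.220 at 2.0 h.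

The numbers in the tables stem from a simulated flask with made-up constants; noise was put on by code.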